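**Strategy**

The route rests on reading the cyclopentane as one half of a bicyclo[3.2.0]heptanone. Ring carbon C-1 (CH3, CH2C=O) and ring carbon C-2 (CH3, enone C=O) are vicinal quaternary centres whose exocyclic CH2 and C=O carbons are cis, a 1,5-diketone; joining these two carbons gives a cyclobutanone. An auxiliary-controlled intramolecular keteniminium–olefin [2+2] cycloaddition of an acyclic 2,6-dimethylhept-6-enamide closes the cyclopentane and this cyclobutanone at once, setting both quaternary centres cis and in the absolute sense. Aldol reaction at the cyclobutanone CH2, alkenyl addition to its carbonyl and oxidation then trigger a strain-releasing retro-aldol opening that unveils the 1,5-diketone.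

Key step: step 3

Assumption: one enantiomer of the trans-amine auxiliary delivers the (1R,5R)-ketone by steric control (olefin approach anti to the nearer pyrrolidine methyl); both enantiomers are equally available, and a calibration run settles which is used in step 1.

Remark: compounds 6, 22, 24 and 25 are carried as mixtures at stereocentres that are erased later; these centres are left undefined in the SMILES.

**Route**

Step 1
Reactants: 1 propanoyl chloride; 2 trans-2,5-dimethylpyrrolidine (the enantiomer that delivers the (1R,5R)-ketone in step 3)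
Product: 3 1-(trans-2,5-dimethylpyrrolidin-1-yl)propan-1-one
Conditions: Et3N, CH2Cl2, 0 °C to rt
Reagents that add atoms: none
Why: Schotten–Baumann-type N-acylation of the secondary amine by the acid chloride should be fast and leaves the two auxiliary stereocentres untouched.

Step 2
Reactants: 3 1-(trans-2,5-dimethylpyrrolidin-1-yl)propan-1-one; 4 5-bromo-2-methylpent-1-ene
Product: 6 1-(trans-2,5-dimethylpyrrolidin-1-yl)-2,6-dimethylhept-6-en-1-one, via lithium amide enolate 5 (not isolated)
Conditions: LiN(i-Pr)2 (LDA), THF, −78 °C; then 4, DMPU, −78 to 0 °C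
Reagents that add atoms: none
Why: Enolate alkylation of the lithium amide enolate with a primary bromide should install the olefin tether, and the new α-centre is irrelevant because it becomes sp2 in step 3.

Step 3
Reactants: 6 1-(trans-2,5-dimethylpyrrolidin-1-yl)-2,6-dimethylhept-6-en-1-one
Product: 9 (1R,5R)-1,5-dimethylbicyclo[3.2.0]heptan-6-one, via keteniminium triflate 7 (not isolated), via cyclobutaniminium triflate 8 (not isolated)
Conditions: Tf2O, 2,4,6-collidine, ClCH2CH2Cl, 0 °C to reflux; then aq. NaHCO3, rt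
Reagents that add atoms: water, O
Why: O-Triflation of the amide and α-deprotonation by collidine give keteniminium 7, whose electrophilic central carbon is attacked by the terminal CH2 of the tethered 1,1-disubstituted olefin while the developing tertiary cationic carbon is captured by the enamine-like α-carbon, an asynchronous thermal [2+2] cycloaddition. The closest known reaction type is the intramolecular keteniminium–olefin [2+2] cycloaddition of ω-alkenyl amides carrying a C2-symmetric trans-2,5-dimethylpyrrolidine auxiliary, the iminium counterpart of the intramolecular ketene–olefin cycloaddition. The cyclopentane closes by 5-exo bond formation between the keteniminium α-carbon and the internal olefin carbon across the three-carbon tether, and the cyclobutane closes by the bond from the central carbon to the olefin CH2. Both new quaternary stereocentres are bridgeheads of a bicyclo[3.2.0]heptane, so their methyl groups are cis by the geometric demand of the ring fusion, and the absolute configuration is controlled by the auxiliary, whose 2- and 5-methyl groups block one approach quadrant irrespective of rotation about the C–N axis. The step needs regioselectivity for the fused over the bridged bicycle, secured by the cation-stabilising methyl group on the internal olefin carbon and the three-atom tether, and facial selectivity, secured by the auxiliary. Hydrolysis of iminium salt 8 should release ketone 9 and the recoverable amine.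

Step 4
Reactants: 10 2,6-dimethylbenzene-1,4-diol
Product: 11 2,6-dimethyl-4-[tri(propan-2-yl)silyloxy]phenol
Conditions: i-Pr3SiCl (1.0 equiv), imidazole, DMF, 0 °C
Reagents that add atoms: chlorotri(propan-2-yl)silane (TIPSCl), CC(C)[Si](Cl)(C(C)C)C(C)C
Why: Silyl ether formation should discriminate sterically, since the hydroxyl flanked by two methyl groups is inert to the bulky chlorosilane while the open hydroxyl reacts.

Step 5
Reactants: 11 2,6-dimethyl-4-[tri(propan-2-yl)silyloxy]phenol
Product: 12 (4-methoxy-3,5-dimethylphenoxy)tri(propan-2-yl)silane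
Conditions: NaH, MeI, THF/DMF, 0 °C to rt
Reagents that add atoms: iodomethane (MeI), CI
Why: Williamson O-methylation of the hindered phenoxide should proceed cleanly, and the aryl triisopropylsilyl ether tolerates NaH.

Step 6
Reactants: 12 (4-methoxy-3,5-dimethylphenoxy)tri(propan-2-yl)silane
Product: 13 [3-(bromomethyl)-4-methoxy-5-methylphenoxy]tri(propan-2-yl)silane
Conditions: NBS (1.0 equiv), AIBN (cat.), PhCF3, 80 °C
Reagents that add atoms: N-bromosuccinimide (NBS), O=C1CCC(=O)N1Br
Why: Wohl–Ziegler benzylic bromination should give a single monobromide because the two methyl groups are equivalent by symmetry, with stoichiometry limiting double bromination.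

Step 7
Reactants: 14 but-3-yn-1-ol; 13 [3-(bromomethyl)-4-methoxy-5-methylphenoxy]tri(propan-2-yl)silane
Product: 16 (3E)-5-{2-methoxy-3-methyl-5-[tri(propan-2-yl)silyloxy]phenyl}-3-methylpent-3-en-1-ol, via alkenylalane 15 (not isolated)
Conditions: Me3Al (3 equiv), Cp2ZrCl2 (25 mol%), CH2Cl2, 0 °C to rt; then 13, Pd(PPh3)4 (5 mol%), THF, rt; aq. HCl work-up
Reagents that add atoms: trimethylaluminium (Me3Al), C[Al](C)C
Why: Negishi zirconium-catalysed carboalumination adds CH3 and Al syn across the alkyne with CH3 on the internal carbon, and palladium-catalysed cross-coupling of the alkenylalane with the benzylic bromide proceeds with retention, which should fix the E trisubstituted alkene.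

Step 8
Reactants: 16 (3E)-5-{2-methoxy-3-methyl-5-[tri(propan-2-yl)silyloxy]phenyl}-3-methylpent-3-en-1-ol
Product: 17 (3E)-5-{2-methoxy-3-methyl-5-[tri(propan-2-yl)silyloxy]phenyl}-3-methylpent-3-enal
Conditions: Dess–Martin periodinane, NaHCO3, CH2Cl2, 0 °C; used crude at once
Reagents that add atoms: none
Why: Dess–Martin oxidation under buffered, non-basic conditions should give the β,γ-unsaturated aldehyde without migration of the alkene into conjugation.

Step 9
Reactants: 18 trimethyl[(2-methylbut-3-yn-2-yl)oxy]silane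
Product: 20 [(3E)-4-iodo-2-methylbut-3-en-2-yl]oxy(trimethyl)silane, via alkenylzirconocene chloride 19 (not isolated)
Conditions: Cp2Zr(H)Cl, CH2Cl2, rt; then I2, 0 °C
Reagents that add atoms: iodine (I2), II
Why: Hydrozirconation with the Schwartz reagent is a syn addition placing Zr on the terminal carbon, and iodinolysis with retention should give the E-alkenyl iodide only.

Step 10
Reactants: 9 (1R,5R)-1,5-dimethylbicyclo[3.2.0]heptan-6-one; 17 (3E)-5-{2-methoxy-3-methyl-5-[tri(propan-2-yl)silyloxy]phenyl}-3-methylpent-3-enal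
Product: 22 (1R,5R)-7-[(3E)-1-hydroxy-5-{2-methoxy-3-methyl-5-[tri(propan-2-yl)silyloxy]phenyl}-3-methylpent-3-en-1-yl]-1,5-dimethylbicyclo[3.2.0]heptan-6-one, via lithium enolate 21 (not isolated)
Conditions: LiN(i-Pr)2 (LDA), THF, −78 °C; then 17, −78 °C; AcOH quench at −78 °C
Reagents that add atoms: none
Why: Aldol addition of the lithium enolate should be regiochemically unambiguous because C-7 is the only enolisable position (the other α-carbon is quaternary), and the two new stereocentres are erased in step 12.

Step 11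
Reactants: 20 [(3E)-4-iodo-2-methylbut-3-en-2-yl]oxy(trimethyl)silane; 22 the aldol adduct of step 10
Product: 24 (1R,5R)-7-[(3E)-1-hydroxy-5-{2-methoxy-3-methyl-5-[tri(propan-2-yl)silyloxy]phenyl}-3-methylpent-3-en-1-yl]-1,5-dimethyl-6-[(1E)-3-methyl-3-(trimethylsilyloxy)but-1-en-1-yl]bicyclo[3.2.0]heptan-6-ol, via alkenyllithium 23 (not isolated)
Conditions: 20 (3 equiv), t-BuLi (6 equiv), Et2O, −78 °C; CeCl3 (anhydrous), THF, −78 °C; then 22, −78 °C; aq. AcOH quench
Reagents that add atoms: none
Why: Iodine–lithium exchange retains the E geometry, and organocerium 1,2-addition to the strained, electrophilic cyclobutanone should outrun enolisation, the new carbinol centre being erased in step 12.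

Step 12
Reactants: 24 the cyclobutanol diol of step 11
Product: 26 (2E)-1-[(1R,2R)-2-{(4E)-6-[2-methoxy-3-methyl-5-(tri(propan-2-yl)silyloxy)phenyl]-4-methyl-2-oxohex-4-en-1-yl}-1,2-dimethylcyclopentyl]-4-methyl-4-(trimethylsilyloxy)pent-2-en-1-one, via β-hydroxy ketone 25 (not isolated)
Conditions: Dess–Martin periodinane, NaHCO3, CH2Cl2, 0 °C to rt; then Et3N (0.2 equiv), 0 °C
Reagents that add atoms: none
Why: Dess–Martin oxidation of the only secondary carbinol gives β-hydroxy ketone 25, whose tertiary cyclobutanol should undergo strain-driven retro-aldol cleavage (the fragmentation half of a de Mayo reaction) to the enone and the CH2C=O arm, so the diastereomer mixture converges while the two quaternary centres are untouched.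

Step 13
Reactants: 26 the bis-silyl ether of step 12
Product: 27 (2E)-4-hydroxy-1-[(1R,2R)-2-{(4E)-6-(5-hydroxy-2-methoxy-3-methylphenyl)-4-methyl-2-oxohex-4-en-1-yl}-1,2-dimethylcyclopentyl]-4-methylpent-2-en-1-one
Conditions: Bu4NF, AcOH (1:1), THF, 0 °C
Reagents that add atoms: none
Why: Fluoride-mediated desilylation buffered with acetic acid should cleave the aryl triisopropylsilyl and the tertiary trimethylsilyl ether without base-induced migration of the β,γ-alkene or retro-Michael opening of the ring.

**Compound list**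

1 | propanoyl chloride | CCC(=O)Cl | starting material
2 | trans-2,5-dimethylpyrrolidine (one enantiomer; auxiliary stereochemistry not shown in the SMILES of 2, 3 and 5–8) | CC1CCC(C)N1 | starting material
3 | 1-(trans-2,5-dimethylpyrrolidin-1-yl)propan-1-one | CCC(=O)N1C(C)CCC1C | intermediate
4 | 5-bromo-2-methylpent-1-ene | C=C(C)CCCBr | starting material
5 | lithium enolate of 3 (formed in situ) | CC=C(O[Li])N1C(C)CCC1C | intermediate
6 | 1-(trans-2,5-dimethylpyrrolidin-1-yl)-2,6-dimethylhept-6-en-1-one (either configuration at C-2) | C=C(C)CCCC(C)C(=O)N1C(C)CCC1C | intermediate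
7 | 1-(2,6-dimethylhepta-1,6-dien-1-ylidene)-trans-2,5-dimethylpyrrolidin-1-ium triflate (formed in situ) | C=C(C)CCCC(C)=C=[N+]1C(C)CCC1C.[O-]S(=O)(=O)C(F)(F)F | intermediate
8 | 1-[(1R,5R)-1,5-dimethylbicyclo[3.2.0]heptan-6-ylidene]-trans-2,5-dimethylpyrrolidin-1-ium triflate (formed in situ) | CC1CCC(C)[N+]1=C1C[C@@]2(C)CCC[C@@]12C.[O-]S(=O)(=O)C(F)(F)F | intermediate
9 | (1R,5R)-1,5-dimethylbicyclo[3.2.0]heptan-6-one | O=C1C[C@@]2(C)CCC[C@@]12C | intermediate
10 | 2,6-dimethylbenzene-1,4-diol | Cc1cc(O)cc(C)c1O | starting material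
11 | 2,6-dimethyl-4-[tri(propan-2-yl)silyloxy]phenol | Cc1cc(O[Si](C(C)C)(C(C)C)C(C)C)cc(C)c1O | intermediate
12 | (4-methoxy-3,5-dimethylphenoxy)tri(propan-2-yl)silane | COc1c(C)cc(O[Si](C(C)C)(C(C)C)C(C)C)cc1C | intermediate
13 | [3-(bromomethyl)-4-methoxy-5-methylphenoxy]tri(propan-2-yl)silane | COc1c(C)cc(O[Si](C(C)C)(C(C)C)C(C)C)cc1CBr | intermediate
14 | but-3-yn-1-ol | C#CCCO | starting material
15 | (E)-alkenylalane, dimethylaluminium alkoxide of 4-(dimethylalumanyl)-3-methylbut-3-en-1-ol (formed in situ) | C[Al](C)/C=C(\C)CCO[Al](C)C | intermediate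
16 | (3E)-5-{2-methoxy-3-methyl-5-[tri(propan-2-yl)silyloxy]phenyl}-3-methylpent-3-en-1-ol | COc1c(C)cc(O[Si](C(C)C)(C(C)C)C(C)C)cc1C/C=C(\C)CCO | intermediate
17 | (3E)-5-{2-methoxy-3-methyl-5-[tri(propan-2-yl)silyloxy]phenyl}-3-methylpent-3-enal | COc1c(C)cc(O[Si](C(C)C)(C(C)C)C(C)C)cc1C/C=C(\C)CC=O | intermediate
18 | trimethyl[(2-methylbut-3-yn-2-yl)oxy]silane | C#CC(C)(C)O[Si](C)(C)C | starting material
19 | chloro[(1E)-3-methyl-3-(trimethylsilyloxy)but-1-en-1-yl]zirconocene (formed in situ; cyclopentadienyl ligands drawn σ-bonded) | C[Si](C)(C)OC(C)(C)/C=C/[Zr](Cl)(C1C=CC=C1)C1C=CC=C1 | intermediate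
20 | [(3E)-4-iodo-2-methylbut-3-en-2-yl]oxy(trimethyl)silane | C[Si](C)(C)OC(C)(C)/C=C/I | intermediate
21 | lithium enolate of 9 (formed in situ) | [Li]OC1=C[C@@]2(C)CCC[C@@]12C | intermediate
22 | (1R,5R)-7-[(3E)-1-hydroxy-5-{2-methoxy-3-methyl-5-[tri(propan-2-yl)silyloxy]phenyl}-3-methylpent-3-en-1-yl]-1,5-dimethylbicyclo[3.2.0]heptan-6-one (mixture at C-7 and the carbinol carbon) | O=C1C(C(O)C/C(C)=C/Cc3cc(O[Si](C(C)C)(C(C)C)C(C)C)cc(C)c3OC)[C@@]2(C)CCC[C@@]12C | intermediate
23 | [(1E)-3-methyl-3-(trimethylsilyloxy)but-1-en-1-yl]lithium (formed in situ) | [Li]/C=C/C(C)(C)O[Si](C)(C)C | intermediate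
24 | (1R,5R)-7-[(3E)-1-hydroxy-5-{2-methoxy-3-methyl-5-[tri(propan-2-yl)silyloxy]phenyl}-3-methylpent-3-en-1-yl]-1,5-dimethyl-6-[(1E)-3-methyl-3-(trimethylsilyloxy)but-1-en-1-yl]bicyclo[3.2.0]heptan-6-ol (mixture at C-6, C-7 and the carbinol carbon) | OC1(/C=C/C(C)(C)O[Si](C)(C)C)C(C(O)C/C(C)=C/Cc3cc(O[Si](C(C)C)(C(C)C)C(C)C)cc(C)c3OC)[C@@]2(C)CCC[C@@]12C | intermediate
25 | β-hydroxy ketone, the 1-oxo analogue of 24 (formed in situ) | OC1(/C=C/C(C)(C)O[Si](C)(C)C)C(C(=O)C/C(C)=C/Cc3cc(O[Si](C(C)C)(C(C)C)C(C)C)cc(C)c3OC)[C@@]2(C)CCC[C@@]12C | intermediate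
26 | (2E)-1-[(1R,2R)-2-{(4E)-6-[2-methoxy-3-methyl-5-(tri(propan-2-yl)silyloxy)phenyl]-4-methyl-2-oxohex-4-en-1-yl}-1,2-dimethylcyclopentyl]-4-methyl-4-(trimethylsilyloxy)pent-2-en-1-one | COc1c(C)cc(O[Si](C(C)C)(C(C)C)C(C)C)cc1C/C=C(\C)CC(=O)C[C@@]1(C)CCC[C@@]1(C)C(=O)/C=C/C(C)(C)O[Si](C)(C)C | intermediate
27 | (2E)-4-hydroxy-1-[(1R,2R)-2-{(4E)-6-(5-hydroxy-2-methoxy-3-methylphenyl)-4-methyl-2-oxohex-4-en-1-yl}-1,2-dimethylcyclopentyl]-4-methylpent-2-en-1-one | COc1c(C)cc(O)cc1C/C=C(\C)CC(=O)C[C@@]1(C)CCC[C@@]1(C)C(=O)/C=C/C(C)(C)O | target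

**Step count and risks**

Total step count: 13. Longest linear sequence: 9 steps (steps 4, 5, 6, 7, 8, 10, 11, 12, 13).

Steps most likely to fail:

1. Step 3. The auxiliary may discriminate the two approach quadrants insufficiently, or the tertiary cationic carbon may lose a proton (ene-type or olefin-isomerisation pathways) before ring closure. Fallback, setting out from 4 and returning at 9: the dilithium salt of propanoic acid (LiN(i-Pr)2, 2 equiv, THF) is alkylated with 4 to give racemic 2,6-dimethylhept-6-enoic acid F1. Oxalyl chloride converts it into 2,6-dimethylhept-6-enoyl chloride F2. Slow addition of F2 to Et3N in refluxing toluene generates the methylketene F3, which should undergo thermal intramolecular ketene–olefin [2+2] cycloaddition to racemic cis-1,5-dimethylbicyclo[3.2.0]heptan-6-one F4. F4 is resolved by addition of lithiated (S)-N,S-dimethyl-S-phenylsulfoximine, chromatographic separation of the adduct of the (1R,5R)-ketone, the β-hydroxysulfoximine F5, and thermolysis of F5 in refluxing toluene, which returns 9.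

2. Step 11. The organometallic may act as a base (enolisation at C-7) or the β-alkoxide may revert by retro-aldol instead of undergoing 1,2-addition at the hindered carbonyl. Fallback, setting out from 22 and returning at 24: alkyne 18 is deprotonated with n-BuLi to the small, weakly basic lithium acetylide F6, which is added to 22 in the presence of CeCl3 to give the propargylic cyclobutanol diol F7. Hydroxyl-directed trans-hydroalumination of F7 with NaAlH2(OCH2CH2OCH3)2 in THF, followed by protonolysis, should give the E-alkene 24.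

3. Step 10. The lithium enolate may deprotonate the β,γ-unsaturated aldehyde with migration of its double bond, or the cyclobutanone enolate may self-condense. Fallback, setting out from 9 and returning at 22: enolate 21 is trapped with Me3SiCl as the silyl enol ether (1R,5R)-1,5-dimethyl-6-(trimethylsilyloxy)bicyclo[3.2.0]hept-6-ene F8, and a Mukaiyama aldol addition of F8 to 17 with BF3·OEt2 in CH2Cl2 at −78 °C, under non-basic conditions, should give 22 after aqueous work-up.

**Further compounds**

F1 | step 3 | 2,6-dimethylhept-6-enoic acid (racemic) | C=C(C)CCCC(C)C(=O)O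
F2 | step 3 | 2,6-dimethylhept-6-enoyl chloride (racemic) | C=C(C)CCCC(C)C(=O)Cl
F3 | step 3 | 2,6-dimethylhepta-1,6-dien-1-one (ketene, formed in situ) | C=C(C)CCCC(C)=C=O
F4 | step 3 | cis-1,5-dimethylbicyclo[3.2.0]heptan-6-one (racemic) | O=C1CC2(C)CCCC12C
F5 | step 3 | (1R,5R)-1,5-dimethyl-6-{[(S)-N-methyl-S-phenylsulfonimidoyl]methyl}bicyclo[3.2.0]heptan-6-ol | CN=[S@](=O)(CC1(O)C[C@@]2(C)CCC[C@@]12C)c1ccccc1
F6 | step 11 | [3-methyl-3-(trimethylsilyloxy)but-1-yn-1-yl]lithium | [Li]C#CC(C)(C)O[Si](C)(C)C
F7 | step 11 | (1R,5R)-7-[(3E)-1-hydroxy-5-{2-methoxy-3-methyl-5-[tri(propan-2-yl)silyloxy]phenyl}-3-methylpent-3-en-1-yl]-1,5-dimethyl-6-[3-methyl-3-(trimethylsilyloxy)but-1-yn-1-yl]bicyclo[3.2.0]heptan-6-ol | OC1(C#CC(C)(C)O[Si](C)(C)C)C(C(O)C/C(C)=C/Cc3cc(O[Si](C(C)C)(C(C)C)C(C)C)cc(C)c3OC)[C@@]2(C)CCC[C@@]12C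
F8 | step 10 | (1R,5R)-1,5-dimethyl-6-(trimethylsilyloxy)bicyclo[3.2.0]hept-6-ene | C[Si](C)(C)OC1=C[C@@]2(C)CCC[C@@]12C
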